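**Plan**

Chain numbering: C1 (alkyne CH) to C15 (methyl); O-a is the oxocane oxygen (C6, C12), O-b the tetrahydrofuran oxygen (C4, C7).
Retrosynthesis: cut C3–Br, then in one event the O-b–C4 bond of the tetrahydrofuran together with C10–Br, then C13–Br, the C12=C13 unit, the O-a insertion between C6 and C12, and the C5–C6 bond.
Enabling feature: O-b, C7, C8, C9 and C10 form a latent tetrahydrofuran (C10–Br is anti to C7–O-b and cis to C9–OH), so O-b can begin as the furan-derived bridge C7–O–C10 of an 8-oxabicyclo[3.2.1]octane, with C4 lying 1,4 to it through C6–C5.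
Forward: the O-b bridge comes with the commercial furan [4+3] adduct; Baeyer–Villiger insertion of O-a closes the oxocane (as a 3,9-dioxabicyclo[4.2.1]nonane); last, an epoxide-triggered oxonium ring switch hands O-b from C10 to C4 and closes the tetrahydrofuran while bromide takes C10.
Stereochemistry: absolute from a chiral borane (C9, hence C7 and C10), a chiral lithium amide (C6) and the Shi catalyst (C3, C4); relative from exo-face attack on the bicycle (C6, C9, C12, C13) and three SN2 inversions (C13, C10, C3).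

Key step: step 15

Assumption: the sense of induction of (−)-Ipc2BH in step 4 and of the (R,R)-lithium amide in step 9 is assigned by analogy (norbornene; the parent meso ketone); both reagents exist in both mirror-image forms and would be exchanged if the sense were opposite.

**Route**

Step 1
Reactants: 1 (E)-pent-2-en-4-yn-1-ol
Product: 4 (E)-5-(trimethylsilyl)pent-2-en-4-yn-1-ol, via dilithium salt 2 (not isolated), via bis-silyl compound 3 (not isolated)
Conditions: n-BuLi (2.1 equiv), THF, −78 °C; TMSCl (2.2 equiv), −78 °C to rt; 1 M HCl, rt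
Reagents that add atoms: chlorotrimethylsilane, C[Si](C)(C)Cl
Why: O,C-dilithiation, double silylation and selective acid hydrolysis of the O–Si bond (C-silylation of a terminal alkyne) should cap the alkyne without touching the (E)-alkene, and no stereocenter is formed.

Step 2
Reactants: 4 (E)-5-(trimethylsilyl)pent-2-en-4-yn-1-ol
Product: 5 (E)-(5-bromopent-3-en-1-yn-1-yl)trimethylsilane
Conditions: CBr4, PPh3, CH2Cl2, 0 °C
Reagents that add atoms: carbon tetrabromide, BrC(Br)(Br)Br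
Why: Appel bromination of a primary allylic alcohol should proceed by SN2 with the (E)-geometry kept, and no stereocenter is formed.

Step 3
Reactants: 6 (1R,5S)-8-oxabicyclo[3.2.1]oct-6-en-3-one (meso)
Product: 7 (1'R,5'S)-spiro[1,3-dioxolane-2,3'-[8]oxabicyclo[3.2.1]oct[6]ene] (meso)
Conditions: ethylene glycol, p-TsOH (cat.), benzene, reflux, Dean–Stark
Reagents that add atoms: ethylene glycol, OCCO
Why: acid-catalysed ketalization masks the ketone against borane and hydride reagents, and the product stays meso.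

Step 4
Reactants: 7 (1'R,5'S)-spiro[1,3-dioxolane-2,3'-[8]oxabicyclo[3.2.1]oct[6]ene]
Product: 9 (1'R,5'R,6'S)-spiro[1,3-dioxolane-2,3'-[8]oxabicyclo[3.2.1]octan]-6'-ol (exo alcohol), via trialkylborane 8 (not isolated)
Conditions: (−)-Ipc2BH, THF, −25 °C; NaOH, H2O2, 0 °C to rt
Reagents that add atoms: hydrogen peroxide, OO
Why: asymmetric hydroboration–oxidation of a meso bicyclic alkene should deliver boron to the exo face of one of the two enantiotopic alkene carbons under control of the chiral borane, which fixes C7, C10 and an exo C9–OH that is inverted in steps 5 and 6.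

Step 5
Reactants: 9 (1'R,5'R,6'S)-spiro[1,3-dioxolane-2,3'-[8]oxabicyclo[3.2.1]octan]-6'-ol
Product: 10 (1'R,5'R)-spiro[1,3-dioxolane-2,3'-[8]oxabicyclo[3.2.1]octan]-6'-one
Conditions: Dess–Martin periodinane, NaHCO3, CH2Cl2, rt
Reagents that add atoms: none
Why: Dess–Martin oxidation gives the ketone so that the C9 configuration can be reset by hydride, and no stereocenter is formed.

Step 6
Reactants: 10 (1'R,5'R)-spiro[1,3-dioxolane-2,3'-[8]oxabicyclo[3.2.1]octan]-6'-one
Product: 11 (1'R,5'R,6'R)-spiro[1,3-dioxolane-2,3'-[8]oxabicyclo[3.2.1]octan]-6'-ol (endo alcohol)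
Conditions: LiBH(s-Bu)3, THF, −78 °C; aq. NH4Cl
Reagents that add atoms: none
Why: hydride reduction of the bicyclic ketone from the exo face (the endo face is covered by the three-carbon bridge and its dioxolane) should give the endo alcohol, which is the C9 configuration of the target.

Step 7
Reactants: 11 (1'R,5'R,6'R)-spiro[1,3-dioxolane-2,3'-[8]oxabicyclo[3.2.1]octan]-6'-ol
Product: 12 (1'R,5'R,6'R)-6'-(tert-butyldimethylsilyloxy)spiro[1,3-dioxolane-2,3'-[8]oxabicyclo[3.2.1]octane]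
Conditions: TBSCl, imidazole, DMF, rt
Reagents that add atoms: tert-butyldimethylsilyl chloride, CC(C)(C)[Si](C)(C)Cl
Why: silylation protects O9 with a group that cannot act as a neighbouring acyl group in the later oxonium chemistry, and no stereocenter is touched.

Step 8
Reactants: 12 (1'R,5'R,6'R)-6'-(tert-butyldimethylsilyloxy)spiro[1,3-dioxolane-2,3'-[8]oxabicyclo[3.2.1]octane]
Product: 13 (1R,5R,6R)-6-(tert-butyldimethylsilyloxy)-8-oxabicyclo[3.2.1]octan-3-one
Conditions: PPTS (cat.), acetone/H2O, 55 °C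
Reagents that add atoms: water, O
Why: mild acid-catalysed ketal hydrolysis should free the ketone while the secondary silyl ether survives, and no stereocenter is touched.

Step 9
Reactants: 13 (1R,5R,6R)-6-(tert-butyldimethylsilyloxy)-8-oxabicyclo[3.2.1]octan-3-one and 5 (E)-(5-bromopent-3-en-1-yn-1-yl)trimethylsilane
Product: 15 (1R,2R,5R,6R)-6-(tert-butyldimethylsilyloxy)-2-[(E)-5-(trimethylsilyl)pent-2-en-4-yn-1-yl]-8-oxabicyclo[3.2.1]octan-3-one, via lithium enolate 14 (not isolated)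
Conditions: (R,R)-bis(1-phenylethyl)amine, n-BuLi, LiCl, THF, −78 °C; then 5, DMPU, −78 to −40 °C
Reagents that add atoms: none
Why: reagent-controlled deprotonation with a chiral lithium amide (known for 8-oxabicyclo[3.2.1]octan-3-ones) should remove the axial proton on the α-carbon remote from the silyloxy group, and SN2 alkylation of the enolate by the allylic bromide on its exo (axial) face sets C6.

Step 10
Reactants: 15 (1R,2R,5R,6R)-6-(tert-butyldimethylsilyloxy)-2-[(E)-5-(trimethylsilyl)pent-2-en-4-yn-1-yl]-8-oxabicyclo[3.2.1]octan-3-one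
Product: 16 (1R,2R,6R,7R)-7-(tert-butyldimethylsilyloxy)-2-[(E)-5-(trimethylsilyl)pent-2-en-4-yn-1-yl]-3,9-dioxabicyclo[4.2.1]nonan-4-one
Conditions: mCPBA, NaHCO3, CH2Cl2, 0 °C to rt
Reagents that add atoms: 3-chloroperoxybenzoic acid, OOC(=O)c1cccc(Cl)c1
Why: Baeyer–Villiger oxidation with migration of the more substituted α-carbon (C6) with retention inserts O-a and closes the oxocane as the bridged lactone, the electron-poor enyne being slow to epoxidise.

Step 11
Reactants: 16 (1R,2R,6R,7R)-7-(tert-butyldimethylsilyloxy)-2-[(E)-5-(trimethylsilyl)pent-2-en-4-yn-1-yl]-3,9-dioxabicyclo[4.2.1]nonan-4-one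
Product: 17 (1R,2R,4Z,6R,7R)-7-(tert-butyldimethylsilyloxy)-4-propylidene-2-[(E)-5-(trimethylsilyl)pent-2-en-4-yn-1-yl]-3,9-dioxabicyclo[4.2.1]nonane
Conditions: CH3CH2CHBr2, Zn, TiCl4, TMEDA, PbCl2 (cat.), THF, 25 °C
Reagents that add atoms: 1,1-dibromopropane, CCC(Br)Br
Why: Takai–Utimoto alkylidenation of the lactone carbonyl should give the (Z)-enol ether (ethyl cis to the ring oxygen), which brings in C13–C15 with the geometry that later defines C13.

Step 12
Reactants: 17 (1R,2R,4Z,6R,7R)-7-(tert-butyldimethylsilyloxy)-4-propylidene-2-[(E)-5-(trimethylsilyl)pent-2-en-4-yn-1-yl]-3,9-dioxabicyclo[4.2.1]nonane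
Product: 19 (R)-1-[(1R,2R,4S,6R,7R)-7-(tert-butyldimethylsilyloxy)-2-[(E)-5-(trimethylsilyl)pent-2-en-4-yn-1-yl]-3,9-dioxabicyclo[4.2.1]nonan-4-yl]propan-1-ol, via spiro-epoxide 18 (not isolated)
Conditions: dimethyldioxirane, acetone/CH2Cl2, −78 °C; i-Bu2AlH, CH2Cl2, −78 °C; aq. potassium sodium tartrate
Reagents that add atoms: dimethyldioxirane, CC1(C)OO1
Why: enol ether epoxidation–reduction, with dimethyldioxirane attacking the electron-rich enol ether on its exo face and aluminium delivering hydride to the acetal carbon syn to the epoxide oxygen, should set C12 (H exo, side chain endo) and C13 (OH) in one operation.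

Step 13
Reactants: 19 (R)-1-[(1R,2R,4S,6R,7R)-7-(tert-butyldimethylsilyloxy)-2-[(E)-5-(trimethylsilyl)pent-2-en-4-yn-1-yl]-3,9-dioxabicyclo[4.2.1]nonan-4-yl]propan-1-ol
Product: 20 (1R,2R,4S,6R,7R)-4-[(S)-1-bromopropyl]-7-(tert-butyldimethylsilyloxy)-2-[(E)-5-(trimethylsilyl)pent-2-en-4-yn-1-yl]-3,9-dioxabicyclo[4.2.1]nonane
Conditions: CBr4, P(n-C8H17)3, toluene, 70 °C
Reagents that add atoms: carbon tetrabromide, BrC(Br)(Br)Br
Why: Appel-type bromination of the secondary alcohol by SN2 inversion should turn the (13R)-carbinol into the (13S)-bromide.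

Step 14
Reactants: 20 (1R,2R,4S,6R,7R)-4-[(S)-1-bromopropyl]-7-(tert-butyldimethylsilyloxy)-2-[(E)-5-(trimethylsilyl)pent-2-en-4-yn-1-yl]-3,9-dioxabicyclo[4.2.1]nonane
Product: 21 (1R,2R,4S,6R,7R)-4-[(S)-1-bromopropyl]-7-(tert-butyldimethylsilyloxy)-2-{[(2S,3S)-3-[(trimethylsilyl)ethynyl]oxiran-2-yl]methyl}-3,9-dioxabicyclo[4.2.1]nonane
Conditions: L-fructose-derived Shi ketone (0.3 equiv), Oxone (2KHSO5·KHSO4·K2SO4), K2CO3, Bu4NHSO4 (cat.), MeCN/dimethoxymethane/aq. Na2B4O7 buffer, 0 °C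
Reagents that add atoms: potassium peroxymonosulfate, [K+].[O-]S(=O)(=O)OO
Why: Shi epoxidation of the trans-enyne, the only alkene left, should give the (3S,4S)-epoxide under catalyst control.

Step 15
Reactants: 21 (1R,2R,4S,6R,7R)-4-[(S)-1-bromopropyl]-7-(tert-butyldimethylsilyloxy)-2-{[(2S,3S)-3-[(trimethylsilyl)ethynyl]oxiran-2-yl]methyl}-3,9-dioxabicyclo[4.2.1]nonane
Product: 24 (S)-1-[(1R,3S,5S,6R,8R,10R)-5-bromo-3-[(S)-1-bromopropyl]-6-(tert-butyldimethylsilyloxy)-2,9-dioxabicyclo[6.3.0]undecan-10-yl]prop-2-yn-1-ol, via tricyclic oxonium zwitterion 22 (not isolated), via ring-switched borate salt 23 (not isolated)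
Conditions: BF3·OEt2 (1.2 equiv), CH2Cl2, −78 °C; Bu4NBr (3 equiv), −78 to −30 °C; K2CO3, MeOH, 0 °C
Reagents that add atoms: tetrabutylammonium bromide, CCCC[N+](CCCC)(CCCC)CCCC.[Br-]
Why: Proposed new method: BF3 activates the alkynyl epoxide, the bridging ether oxygen O-b opens it at C4 (inversion) to give tricyclic oxonium zwitterion 22, and bromide then cleaves the O-b–C10 bond by SN2 at the bridgehead carbon, so that the oxygen bridge is handed from C10 to C4 and the 9-oxabicyclo[4.2.1]nonane becomes the fused tetrahydrofuran–oxocane. The closest known reaction types are Lewis-acid epoxide opening by ether oxygen to oxonium ions in polyether cascades, halide opening of bicyclic and tricyclic oxonium ions in bromonium-induced ring expansions, and boron-halide cleavage of 7-oxanorbornanes to trans-4-halocyclohexanols. The tetrahydrofuran ring closes in the 5-exo-tet mode at the epoxide. C4 is set by inversion of the epoxide carbon fixed in step 14 while C3 keeps its configuration, and C10 is set by inversion at the former bridgehead, which puts bromine cis to the C9 silyloxy group. The step needs O-b, not O-a or bromide, to open the epoxide, which is secured by the exo C5 arm that holds C4 over O-b (O-a could only close a four-membered ring or attack the inductively deactivated propargylic C3) and by adding bromide only after ionisation. It also needs oxonium opening at C10 and not at C7 or C4, which should be favoured because C7 is flanked by the fully substituted C6 and its cleavage would leave two eight-membered rings, C4 is shielded by the branched borate-bearing C3, and only cleavage at C10 releases the strain of the bridged bicycle.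

Step 16
Reactants: 24 (S)-1-[(1R,3S,5S,6R,8R,10R)-5-bromo-3-[(S)-1-bromopropyl]-6-(tert-butyldimethylsilyloxy)-2,9-dioxabicyclo[6.3.0]undecan-10-yl]prop-2-yn-1-ol
Product: 25 (1R,3S,5S,6R,8R,10R)-5-bromo-3-[(S)-1-bromopropyl]-10-[(R)-1-bromoprop-2-yn-1-yl]-6-(tert-butyldimethylsilyloxy)-2,9-dioxabicyclo[6.3.0]undecane
Conditions: CBr4, PPh3, 2,6-lutidine, CH2Cl2, −20 to 0 °C
Reagents that add atoms: carbon tetrabromide, BrC(Br)(Br)Br
Why: Appel bromination of the propargylic alcohol by SN2 inversion should convert the (3S)-carbinol into the (3R)-bromide.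

Step 17
Reactants: 25 (1R,3S,5S,6R,8R,10R)-5-bromo-3-[(S)-1-bromopropyl]-10-[(R)-1-bromoprop-2-yn-1-yl]-6-(tert-butyldimethylsilyloxy)-2,9-dioxabicyclo[6.3.0]undecane
Product: 26 (1R,3S,5S,6R,8R,10R)-5-bromo-3-[(S)-1-bromopropyl]-10-[(R)-1-bromoprop-2-yn-1-yl]-2,9-dioxabicyclo[6.3.0]undecan-6-ol (CNP0115352.1)
Conditions: HF·pyridine, pyridine, THF, 0 °C to rt
Reagents that add atoms: none
Why: acidic fluoride desilylation should free the C9 hydroxyl under non-basic conditions that spare the propargylic and the two secondary bromides, and no stereocenter is touched.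

**Compound list**

1 | (E)-pent-2-en-4-yn-1-ol | OC/C=C/C#C | starting material
2 | dilithium salt of 1 (lithium alkoxide, lithium acetylide) | [Li]OC/C=C/C#C[Li] | intermediate
3 | (E)-trimethyl{[5-(trimethylsilyl)pent-2-en-4-yn-1-yl]oxy}silane | C[Si](C)(C)OC/C=C/C#C[Si](C)(C)C | intermediate
4 | (E)-5-(trimethylsilyl)pent-2-en-4-yn-1-ol | OC/C=C/C#C[Si](C)(C)C | intermediate
5 | (E)-(5-bromopent-3-en-1-yn-1-yl)trimethylsilane | BrC/C=C/C#C[Si](C)(C)C | intermediate
6 | (1R,5S)-8-oxabicyclo[3.2.1]oct-6-en-3-one (meso) | C1C(=O)C[C@H]2O[C@@H]1C=C2 | starting material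
7 | (1'R,5'S)-spiro[1,3-dioxolane-2,3'-[8]oxabicyclo[3.2.1]oct[6]ene] (meso) | C1C2(OCCO2)C[C@H]3O[C@@H]1C=C3 | intermediate
8 | exo-6'-[bis(isopinocampheyl)boryl] adduct of 7 | C1C2(OCCO2)C[C@H]3O[C@@H]1C[C@@H]3B([C@@H]4C[C@@H]5C[C@H]([C@H]4C)C5(C)C)[C@@H]4C[C@@H]5C[C@H]([C@H]4C)C5(C)C | intermediate
9 | (1'R,5'R,6'S)-spiro[1,3-dioxolane-2,3'-[8]oxabicyclo[3.2.1]octan]-6'-ol (exo alcohol) | C1C2(OCCO2)C[C@H]3O[C@@H]1C[C@@H]3O | intermediate
10 | (1'R,5'R)-spiro[1,3-dioxolane-2,3'-[8]oxabicyclo[3.2.1]octan]-6'-one | C1C2(OCCO2)C[C@H]3O[C@@H]1CC3=O | intermediate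
11 | (1'R,5'R,6'R)-spiro[1,3-dioxolane-2,3'-[8]oxabicyclo[3.2.1]octan]-6'-ol (endo alcohol) | C1C2(OCCO2)C[C@H]3O[C@@H]1C[C@H]3O | intermediate
12 | (1'R,5'R,6'R)-6'-(tert-butyldimethylsilyloxy)spiro[1,3-dioxolane-2,3'-[8]oxabicyclo[3.2.1]octane] | C1C2(OCCO2)C[C@H]3O[C@@H]1C[C@H]3O[Si](C)(C)C(C)(C)C | intermediate
13 | (1R,5R,6R)-6-(tert-butyldimethylsilyloxy)-8-oxabicyclo[3.2.1]octan-3-one | C1C(=O)C[C@H]2O[C@@H]1C[C@H]2O[Si](C)(C)C(C)(C)C | intermediate
14 | lithium enolate of 13 (C2=C3, on the α-carbon remote from the silyloxy group) | C1=C(O[Li])C[C@H]2O[C@@H]1C[C@H]2O[Si](C)(C)C(C)(C)C | intermediate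
15 | (1R,2R,5R,6R)-6-(tert-butyldimethylsilyloxy)-2-[(E)-5-(trimethylsilyl)pent-2-en-4-yn-1-yl]-8-oxabicyclo[3.2.1]octan-3-one | C[Si](C)(C)C#C/C=C/C[C@H]1C(=O)C[C@H]2O[C@@H]1C[C@H]2O[Si](C)(C)C(C)(C)C | intermediate
16 | (1R,2R,6R,7R)-7-(tert-butyldimethylsilyloxy)-2-[(E)-5-(trimethylsilyl)pent-2-en-4-yn-1-yl]-3,9-dioxabicyclo[4.2.1]nonan-4-one | C[Si](C)(C)C#C/C=C/C[C@H]1OC(=O)C[C@H]2O[C@@H]1C[C@H]2O[Si](C)(C)C(C)(C)C | intermediate
17 | (1R,2R,4Z,6R,7R)-7-(tert-butyldimethylsilyloxy)-4-propylidene-2-[(E)-5-(trimethylsilyl)pent-2-en-4-yn-1-yl]-3,9-dioxabicyclo[4.2.1]nonane | C[Si](C)(C)C#C/C=C/C[C@H]1O/C(=C\CC)C[C@H]2O[C@@H]1C[C@H]2O[Si](C)(C)C(C)(C)C | intermediate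
18 | exo spiro-epoxide of 17 (oxirane on C4 and the propylidene carbon) | C[Si](C)(C)C#C/C=C/C[C@H]1O[C@@]3(O[C@@H]3CC)C[C@H]2O[C@@H]1C[C@H]2O[Si](C)(C)C(C)(C)C | intermediate
19 | (R)-1-[(1R,2R,4S,6R,7R)-7-(tert-butyldimethylsilyloxy)-2-[(E)-5-(trimethylsilyl)pent-2-en-4-yn-1-yl]-3,9-dioxabicyclo[4.2.1]nonan-4-yl]propan-1-ol | C[Si](C)(C)C#C/C=C/C[C@H]1O[C@H]([C@H](O)CC)C[C@H]2O[C@@H]1C[C@H]2O[Si](C)(C)C(C)(C)C | intermediate
20 | (1R,2R,4S,6R,7R)-4-[(S)-1-bromopropyl]-7-(tert-butyldimethylsilyloxy)-2-[(E)-5-(trimethylsilyl)pent-2-en-4-yn-1-yl]-3,9-dioxabicyclo[4.2.1]nonane | C[Si](C)(C)C#C/C=C/C[C@H]1O[C@H]([C@@H](Br)CC)C[C@H]2O[C@@H]1C[C@H]2O[Si](C)(C)C(C)(C)C | intermediate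
21 | (1R,2R,4S,6R,7R)-4-[(S)-1-bromopropyl]-7-(tert-butyldimethylsilyloxy)-2-{[(2S,3S)-3-[(trimethylsilyl)ethynyl]oxiran-2-yl]methyl}-3,9-dioxabicyclo[4.2.1]nonane | C[Si](C)(C)C#C[C@@H]1O[C@H]1C[C@H]2O[C@H]([C@@H](Br)CC)C[C@H]3O[C@@H]2C[C@H]3O[Si](C)(C)C(C)(C)C | intermediate
22 | tricyclic oxonium zwitterion (O-b bonded to C4, C7 and C10; C3–O–BF3 borate) | C[Si](C)(C)C#C[C@H](O[B-](F)(F)F)[C@H]1C[C@H]2O[C@H]([C@@H](Br)CC)C[C@@H]3[C@H](O[Si](C)(C)C(C)(C)C)C[C@H]2[O+]13 | intermediate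
23 | tetrabutylammonium trifluoroborate of the ring-switched C3 alkoxide (C10 bromide, alkyne still silylated) | C[Si](C)(C)C#C[C@H](O[B-](F)(F)F)[C@H]1C[C@H]2O[C@H]([C@@H](Br)CC)C[C@H](Br)[C@H](O[Si](C)(C)C(C)(C)C)C[C@H]2O1.CCCC[N+](CCCC)(CCCC)CCCC | intermediate
24 | (S)-1-[(1R,3S,5S,6R,8R,10R)-5-bromo-3-[(S)-1-bromopropyl]-6-(tert-butyldimethylsilyloxy)-2,9-dioxabicyclo[6.3.0]undecan-10-yl]prop-2-yn-1-ol | C#C[C@H](O)[C@H]1C[C@H]2O[C@H]([C@@H](Br)CC)C[C@H](Br)[C@H](O[Si](C)(C)C(C)(C)C)C[C@H]2O1 | intermediate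
25 | (1R,3S,5S,6R,8R,10R)-5-bromo-3-[(S)-1-bromopropyl]-10-[(R)-1-bromoprop-2-yn-1-yl]-6-(tert-butyldimethylsilyloxy)-2,9-dioxabicyclo[6.3.0]undecane | C#C[C@@H](Br)[C@H]1C[C@H]2O[C@H]([C@@H](Br)CC)C[C@H](Br)[C@H](O[Si](C)(C)C(C)(C)C)C[C@H]2O1 | intermediate
26 | (1R,3S,5S,6R,8R,10R)-5-bromo-3-[(S)-1-bromopropyl]-10-[(R)-1-bromoprop-2-yn-1-yl]-2,9-dioxabicyclo[6.3.0]undecan-6-ol | C#C[C@@H](Br)[C@H]1C[C@H]2O[C@H]([C@@H](Br)CC)C[C@H](Br)[C@H](O)C[C@H]2O1 | target

**Count and risks**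

Total step count: 17. Longest linear sequence: 15 steps (steps 3 to 17, from ketone 6).

The three steps most likely to fail:

Step 15 (proposed new method). Bromide may open the oxonium ion at C4 or C7 instead of C10, may open the BF3-activated epoxide directly, or O-a may take part in place of O-b. The fallback uses known chemistry and separates the two bond changes. It sets out from 20. The bridging ether is cleaved first with dimethylboron bromide (Me2BBr, Et3N, CH2Cl2, −78 °C), by SN2 of bromide at the less hindered bridgehead C10 with inversion, to give bromo alcohol F1. Shi epoxidation under the conditions of step 14 gives epoxy alcohol F2. Camphorsulfonic acid (CH2Cl2, 0 °C) then closes the tetrahydrofuran by 5-exo opening of the epoxide by the free C7 hydroxyl to give C-silyl alcohol F3. K2CO3 in MeOH removes the alkyne silyl group, and the fallback comes back to the route at 24.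

Step 9. Enolisation may occur on the wrong α-carbon, the enolate may β-eliminate with opening of the oxygen bridge before it is alkylated, or the axial side chain may epimerise. The fallback sets out from 13. The same chiral lithium amide is used with TMSCl present as an internal quench, the best-established mode for these ketones, to give silyl enol ether F4. Alcohol 4 is converted with methyl chloroformate and pyridine into allylic carbonate F5. A Tsuji–Trost allylation of F4 with F5 (Pd(PPh3)4, a zerovalent palladium complex, THF) should then form the C5–C6 bond at the terminal allyl carbon and on the exo face of the enolate, and the fallback comes back to the route at 15.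

Step 11. Alkylidenation of the hindered bridged lactone may be slow, may enolise the lactone, or may give poor (Z)/(E) control, which would erode the C13 configuration set in step 12. The fallback sets out from 16. Addition of 2-lithio-2-ethyl-1,3-dithiane (THF, −78 °C) gives hemiketal F6. Et3SiH with BF3·OEt2 reduces it through the oxocarbenium ion with hydride attack on the exo face to give dithianyl ether F7. MeI and CaCO3 in aqueous MeCN unmask ethyl ketone F8. Chelation-controlled reduction with Zn(BH4)2 (Et2O, −20 °C) should give the anti alkoxy alcohol, and the fallback comes back to the route at 19.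

Further compounds
F1 | step 15 | (2R,3R,5R,6S,8S)-6-bromo-8-[(S)-1-bromopropyl]-5-(tert-butyldimethylsilyloxy)-2-[(E)-5-(trimethylsilyl)pent-2-en-4-yn-1-yl]oxocan-3-ol | C[Si](C)(C)C#C/C=C/C[C@H]1O[C@H]([C@@H](Br)CC)C[C@H](Br)[C@H](O[Si](C)(C)C(C)(C)C)C[C@H]1O
F2 | step 15 | (2R,3R,5R,6S,8S)-6-bromo-8-[(S)-1-bromopropyl]-5-(tert-butyldimethylsilyloxy)-2-{[(2S,3S)-3-[(trimethylsilyl)ethynyl]oxiran-2-yl]methyl}oxocan-3-ol | C[Si](C)(C)C#C[C@@H]1O[C@H]1C[C@H]2O[C@H]([C@@H](Br)CC)C[C@H](Br)[C@H](O[Si](C)(C)C(C)(C)C)C[C@H]2O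
F3 | step 15 | (S)-1-[(1R,3S,5S,6R,8R,10R)-5-bromo-3-[(S)-1-bromopropyl]-6-(tert-butyldimethylsilyloxy)-2,9-dioxabicyclo[6.3.0]undecan-10-yl]-3-(trimethylsilyl)prop-2-yn-1-ol | C[Si](C)(C)C#C[C@H](O)[C@H]1C[C@H]2O[C@H]([C@@H](Br)CC)C[C@H](Br)[C@H](O[Si](C)(C)C(C)(C)C)C[C@H]2O1
F4 | step 9 | trimethylsilyl enol ether of 13 (C2=C3, remote from the silyloxy group) | C1=C(O[Si](C)(C)C)C[C@H]2O[C@@H]1C[C@H]2O[Si](C)(C)C(C)(C)C
F5 | step 9 | methyl (E)-5-(trimethylsilyl)pent-2-en-4-yn-1-yl carbonate | COC(=O)OC/C=C/C#C[Si](C)(C)C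
F6 | step 11 | (1R,2R,6R,7R)-7-(tert-butyldimethylsilyloxy)-4-(2-ethyl-1,3-dithian-2-yl)-2-[(E)-5-(trimethylsilyl)pent-2-en-4-yn-1-yl]-3,9-dioxabicyclo[4.2.1]nonan-4-ol (hemiketal, C4 unassigned) | C[Si](C)(C)C#C/C=C/C[C@H]1OC(O)(C3(CC)SCCCS3)C[C@H]2O[C@@H]1C[C@H]2O[Si](C)(C)C(C)(C)C
F7 | step 11 | (1R,2R,4S,6R,7R)-7-(tert-butyldimethylsilyloxy)-4-(2-ethyl-1,3-dithian-2-yl)-2-[(E)-5-(trimethylsilyl)pent-2-en-4-yn-1-yl]-3,9-dioxabicyclo[4.2.1]nonane | C[Si](C)(C)C#C/C=C/C[C@H]1O[C@H](C3(CC)SCCCS3)C[C@H]2O[C@@H]1C[C@H]2O[Si](C)(C)C(C)(C)C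
F8 | step 11 | 1-[(1R,2R,4S,6R,7R)-7-(tert-butyldimethylsilyloxy)-2-[(E)-5-(trimethylsilyl)pent-2-en-4-yn-1-yl]-3,9-dioxabicyclo[4.2.1]nonan-4-yl]propan-1-one | C[Si](C)(C)C#C/C=C/C[C@H]1O[C@H](C(=O)CC)C[C@H]2O[C@@H]1C[C@H]2O[Si](C)(C)C(C)(C)C
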